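C1 = ring-fusion C(CH3), C2 = CH-OAc, C3 = CH2, C4 = C(OH)(iPr), C5 = ring-fusion CH, C6 = CH-O-anisoyl, C7 = CH2, C8/C9 = epoxide C(CH3)/CH, C10 = CHOH; β is the face that carries the C1 methyl.
Enabling feature: in the seven-membered ring (C1, C5, C6, C7, C8, C9, C10) the lone methylene C7 separates the C5-C6 edge (H/O-acyl) from the C8-C9 edge (oxirane). The ring is therefore a disguised cyclohepta-1,4-diene, and the bond opposite C7, C1 (quaternary) to C10 (carbinol), is the σ bond that a cis-divinylcyclopropane rearrangement creates.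
Retrosynthesis: the ester, the oxirane oxygen, the C5-H/C6-O pair and the C4-isopropyl bond are stripped back to a dienone. Then C1-C10 is cut (C6-C8 re-forms, seven contracts to three), then C9=C10 (olefination), then C5-C6 (cross-coupling), giving an iodoenone and an iodocyclopropane.
Forward: the five-membered ring is bought, the cyclopropane is made separately, and the two are joined at C5-C6. The Cope ring expansion turns the three-membered ring into the seven-membered ring fused to the cyclopentenone, and the C8-C9 oxirane is closed last.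
Stereochemistry: C2 comes with (R)-4-silyloxycyclopentenone. The cyclopropane carbons C6/C8 come from a ligand-controlled Simmons-Smith reaction and are relayed to C1 through the boat transition state. C4 and C10 arise by α-face additions to the locked bicycle. C5, C6, C8 and C9 arise from hydroxyl-directed steps (4β-OH gives the 5β,6β-epoxide and then 5α-H; 4β-OH gives 6α-OH; 6α-OH gives the 8α,9α-epoxide).

Key step: step 9

Remark: the facial sense known for the (4R,5R)-dioxaborolane in cyclopropanations of E-, Z- and 2-substituted allylic alcohols is assumed to hold for alcohol 7; if it is reversed, the (4S,5S) ligand is used.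

Step 1
Reactants: 1 (R)-4-(tert-butyldimethylsilyloxy)cyclopent-2-en-1-one
Product: 2 (3R,4R)-4-(tert-butyldimethylsilyloxy)-3-methyl-1-(trimethylsilyloxy)cyclopent-1-ene (methyl trans to OTBS)
Conditions: Me2CuLi (from MeLi, CuI), TMSCl, Et2O/THF, -78 °C
Reagents that add atoms: lithium dimethylcuprate [Li+].C[Cu-]C; chlorotrimethylsilane C[Si](C)(C)Cl
Why: Gilman cuprate 1,4-addition with in situ silyl trapping puts the methyl on the future C1 anti to the silyloxy group (a centre erased in step 2) and fixes the enolate regiochemistry for reoxidation.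

Step 2
Reactants: 2 (3R,4R)-4-(tert-butyldimethylsilyloxy)-3-methyl-1-(trimethylsilyloxy)cyclopent-1-ene
Product: 3 (R)-4-(tert-butyldimethylsilyloxy)-3-methylcyclopent-2-en-1-one
Conditions: Pd(OAc)2 (10 mol %), O2 (1 atm), DMSO, rt
Reagents that add atoms: none
Why: In this Saegusa-Ito oxidation (aerobic catalytic variant) the C2-bound palladium enolate has only the C3-H for syn β-hydride elimination, so the enone returns with the methyl on its β-carbon and the silyloxy centre untouched.

Step 3
Reactants: 3 (R)-4-(tert-butyldimethylsilyloxy)-3-methylcyclopent-2-en-1-one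
Product: 4 (R)-4-(tert-butyldimethylsilyloxy)-2-iodo-3-methylcyclopent-2-en-1-one
Conditions: I2, PhI(OCOCF3)2, pyridine, CH2Cl2, rt, dark
Reagents that add atoms: iodine II
Why: Electrophilic α-iodination of the enone uses the pyridine-buffered I2/hypervalent-iodine couple as an I+ source, because iodine/pyridine alone is sluggish on β-substituted enones; the stereocentre is not involved.

Step 4
Reactants: 5 propargyl alcohol
Product: 7 (Z)-3-iodo-2-methylprop-2-en-1-ol, via (Z)-alkenylmagnesium alkoxide 6 (not isolated)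
Conditions: MeMgBr (2.5 equiv), CuI (10 mol %), Et2O/THF, -10 °C to rt; then I2, 0 °C
Reagents that add atoms: methylmagnesium bromide C[Mg]Br; iodine II
Why: Copper-catalysed anti-carbomagnesiation of the propargylic alkoxide places the methyl on the internal carbon (C8) and magnesium on the terminus (C6) within a chelate, so iodinolysis with retention should give only the Z iodide.

Step 5
Reactants: 7 (Z)-3-iodo-2-methylprop-2-en-1-ol
Product: 8 [(1R,2R)-2-iodo-1-methylcyclopropyl]methanol (iodine cis to CH2OH)
Conditions: Et2Zn, CH2I2, DME, (4R,5R)-2-butyl-N,N,N',N'-tetramethyl-1,3,2-dioxaborolane-4,5-dicarboxamide (1.2 equiv), CH2Cl2, -10 °C to rt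
Reagents that add atoms: diiodomethane ICI
Why: In this Charette asymmetric Simmons-Smith cyclopropanation the zinc alkoxide bound to the chiral dioxaborolane delivers CH2 (C7) to one alkene face stereospecifically, so the Z geometry becomes the cis I/CH2OH relation and the ligand sets both ring stereocentres.

Step 6
Reactants: 8 [(1R,2R)-2-iodo-1-methylcyclopropyl]methanol; 4 (R)-4-(tert-butyldimethylsilyloxy)-2-iodo-3-methylcyclopent-2-en-1-one
Product: 11 (4R)-4-(tert-butyldimethylsilyloxy)-2-[(1R,2S)-2-(hydroxymethyl)-2-methylcyclopropyl]-3-methylcyclopent-2-en-1-one, via dilithiated cyclopropylmethanol 9 (not isolated), via cyclopropylzinc chloride 10 (not isolated)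
Conditions: 8, t-BuLi (3.1 equiv), Et2O, -78 °C; ZnCl2 (2.2 equiv), THF, -78 to 0 °C; then 4, Pd2(dba)3 (2.5 mol %), SPhos (10 mol %), THF, rt to 45 °C
Reagents that add atoms: none
Why: Negishi coupling forms C5-C6 because cyclopropyllithium and cyclopropylzinc species are configurationally stable and couple with retention, α-iodoenones are established electrophiles, and the zinc alkoxide is too weak a base to expel the silyloxy group.

Step 7
Reactants: 11 (4R)-4-(tert-butyldimethylsilyloxy)-2-[(1R,2S)-2-(hydroxymethyl)-2-methylcyclopropyl]-3-methylcyclopent-2-en-1-one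
Product: 12 (4R)-4-(tert-butyldimethylsilyloxy)-2-[(1R,2S)-2-formyl-2-methylcyclopropyl]-3-methylcyclopent-2-en-1-one
Conditions: Dess-Martin periodinane, pyridine, CH2Cl2, 0 °C; cold work-up, used at once
Reagents that add atoms: none
Why: Buffered Dess-Martin oxidation gives an aldehyde that cannot epimerise (C8 is quaternary), and the low temperature holds back the reversible retro-Claisen shift open to cis-alkenyl cyclopropanecarbaldehydes.

Step 8
Reactants: 12 (4R)-4-(tert-butyldimethylsilyloxy)-2-[(1R,2S)-2-formyl-2-methylcyclopropyl]-3-methylcyclopent-2-en-1-one; 13 2-(dichloromethyl)-4,4,5,5-tetramethyl-1,3,2-dioxaborolane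
Product: 15 (4R)-4-(tert-butyldimethylsilyloxy)-3-methyl-2-{(1R,2R)-2-methyl-2-[(E)-2-(4,4,5,5-tetramethyl-1,3,2-dioxaborolan-2-yl)ethenyl]cyclopropyl}cyclopent-2-en-1-one, via gem-dichromium boronate 14 (not isolated)
Conditions: 13 (2 equiv), CrCl2 (8 equiv), LiI (4 equiv), THF, 0 °C to rt
Reagents that add atoms: none
Why: In this Takai-Utimoto chromium(II) boryl-olefination the gem-dichromium reagent adds only to the aldehyde (the enone carbonyl is inert to it), and elimination from the less crowded adduct should give the E-alkenylboronate, which brings in C10.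

Step 9
Reactants: 15 (4R)-4-(tert-butyldimethylsilyloxy)-3-methyl-2-{(1R,2R)-2-methyl-2-[(E)-2-(4,4,5,5-tetramethyl-1,3,2-dioxaborolan-2-yl)ethenyl]cyclopropyl}cyclopent-2-en-1-one
Product: 16 2β-(tert-butyldimethylsilyloxy)-1β,8-dimethyl-10α-(pinacolatoboryl)bicyclo[5.3.0]deca-5,8-dien-4-one (target numbering; C5=C6, C8=C9)
Conditions: PhMe (dilute), BHT (cat.), 110 °C, sealed tube
Reagents that add atoms: none
Why: A concerted, thermally allowed [3,3]-sigmatropic shift runs through the endo-boat array of the cis-dialkenylcyclopropane: the strained C6-C8 σ bond breaks while C1-C10 forms, and the π bonds move to C5=C6 and C8=C9 with C7 as the CH2 between them. The closest known reaction type is the divinylcyclopropane-cycloheptadiene (Cope) rearrangement of cyclopropyl-substituted cycloalkenones, which is known to build hydroazulenes and angular quaternary carbons. The seven-membered ring is closed by ring expansion (three to seven, driven by release of cyclopropane strain) and becomes fused to the five-membered ring along C1-C5, with no chain cyclisation involved. C1 is controlled by the cyclopropane configuration, because in the only reactive boat geometry the (1R,2R)-cyclopropane lies under the α face of the enone, so C10 bonds from α and the methyl ends β, which is also the face anti to the 2β-silyloxy group (matched case). C10 is controlled by the alkene geometry, since the E-boryl group points outward like C2 and boron therefore ends α, trans to the C1 methyl. The step needs clean [3,3] reactivity rather than cyclopropane epimerisation or loss of boron, and the cis relation fixed in steps 4 to 6, the single inward substituent (C1 methyl), the flat C4 carbonyl and the neutral medium for the robust pinacol ester should secure this at moderate temperature.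

Step 10
Reactants: 16 2β-(tert-butyldimethylsilyloxy)-1β,8-dimethyl-10α-(pinacolatoboryl)bicyclo[5.3.0]deca-5,8-dien-4-one
Product: 17 2β-(tert-butyldimethylsilyloxy)-10α-hydroxy-1β,8-dimethylbicyclo[5.3.0]deca-5,8-dien-4-one
Conditions: NaBO3·4H2O (3 equiv), THF/H2O, 0 °C to rt
Reagents that add atoms: sodium perborate [Na+].[Na+].O[B-]1(O)OO[B-](O)(O)OO1
Why: Perborate oxidation of the C-B bond goes by 1,2-migration with retention and without allylic shift, giving the 10α-alcohol, and this mild oxidant is chosen to spare the enone and the β-silyloxy ketone.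

Step 11
Reactants: 17 2β-(tert-butyldimethylsilyloxy)-10α-hydroxy-1β,8-dimethylbicyclo[5.3.0]deca-5,8-dien-4-one; 18 isopropylmagnesium chloride
Product: 20 2β-(tert-butyldimethylsilyloxy)dauca-5,8-diene-4β,10α-diol (4α-isopropyl), via isopropylcerium dichloride 19 (not isolated)
Conditions: anhydrous CeCl3 (4.5 equiv), 18 (4 equiv), THF, -78 °C; then 17, -78 to -20 °C
Reagents that add atoms: none
Why: The weakly basic, oxophilic reagent of this Imamoto organocerium 1,2-addition suppresses enolisation, β-elimination, reduction and 1,4-addition, and it should attack C4 from the α face because the β face carries both the C1 methyl and the C2 silyloxy group in a 1,3-relation, giving 4β-OH/4α-isopropyl.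

Step 12
Reactants: 20 2β-(tert-butyldimethylsilyloxy)dauca-5,8-diene-4β,10α-diol
Product: 21 dauca-5,8-diene-2β,4β,10α-triol
Conditions: TBAF, THF, rt to 40 °C
Reagents that add atoms: none
Why: Fluoride desilylation is done at the one stage where the molecule holds no carbonyl group, so neither β-elimination nor retro-aldol cleavage can follow.

Step 13
Reactants: 21 dauca-5,8-diene-2β,4β,10α-triol
Product: 22 2β,4β-dihydroxydauca-5,8-dien-10-one
Conditions: activated MnO2, CH2Cl2, rt
Reagents that add atoms: none
Why: Manganese dioxide oxidises only the secondary allylic alcohol, so C10 becomes the enone carbonyl, the tertiary C4-OH and the saturated C2-OH stay, and the α configuration delivered by the rearrangement is erased on purpose.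

Step 14
Reactants: 22 2β,4β-dihydroxydauca-5,8-dien-10-one
Product: 23 2β-acetoxy-4β-hydroxydauca-5,8-dien-10-one
Conditions: Ac2O, pyridine, DMAP (cat.), CH2Cl2, 0 °C to rt
Reagents that add atoms: acetic anhydride CC(=O)OC(C)=O
Why: DMAP-catalysed acetylation finds a single acylable hydroxyl, because C4-OH is tertiary and crowded and C10 is a ketone at this stage, and this is what tells O2 apart from O10.

Step 15
Reactants: 23 2β-acetoxy-4β-hydroxydauca-5,8-dien-10-one
Product: 24 2β-acetoxydauca-5,8-diene-4β,10β-diol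
Conditions: NaBH4, CeCl3·7H2O, MeOH, -78 to -40 °C; pH 7 buffer quench
Reagents that add atoms: none
Why: In this Luche 1,2-reduction the ring-locked boat of the cycloheptadienone exposes its convex α face while the axial C1 methyl screens the β face, so hydride should enter from α and give 10β-OH, and the cold non-basic medium discourages O2-to-O10 acetyl migration.

Step 16
Reactants: 24 2β-acetoxydauca-5,8-diene-4β,10β-diol
Product: 25 2β-acetoxy-10β-(triethylsilyloxy)dauca-5,8-dien-4β-ol
Conditions: TESOTf (1.05 equiv), 2,6-lutidine, CH2Cl2, -78 °C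
Reagents that add atoms: triethylsilyl triflate CC[Si](CC)(CC)OS(=O)(=O)C(F)(F)F
Why: Kinetically controlled silylation selects the secondary C10 hydroxyl over the tertiary one, which masks the only group that could steer an oxidant to C8=C9 and leaves 4β-OH free as a directing group.

Step 17
Reactants: 25 2β-acetoxy-10β-(triethylsilyloxy)dauca-5,8-dien-4β-ol
Product: 26 2β-acetoxy-5β,6β-epoxy-10β-(triethylsilyloxy)dauc-8-en-4β-ol
Conditions: VO(acac)2 (5 mol %), t-BuOOH (decane), CH2Cl2, 0 °C to rt
Reagents that add atoms: tert-butyl hydroperoxide CC(C)(C)OO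
Why: In vanadium-catalysed hydroxyl-directed epoxidation only the alkene allylic to a free hydroxyl reacts, which settles the C5=C6 versus C8=C9 choice that undirected reagents (boranes, peracids) would decide for the less hindered C8=C9, and oxygen is delivered syn to 4β-OH.

Step 18
Reactants: 26 2β-acetoxy-5β,6β-epoxy-10β-(triethylsilyloxy)dauc-8-en-4β-ol
Product: 27 2β-acetoxy-10β-(triethylsilyloxy)-5αH-dauc-8-ene-4β,6β-diol (trans ring fusion)
Conditions: Cp2TiCl2 (2.5 equiv), Zn dust, THF, rt; 1,4-cyclohexadiene (10 equiv), then 26, rt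
Reagents that add atoms: none
Why: In this titanocene(III) reductive epoxide opening (RajanBabu-Nugent reaction) homolysis gives the more substituted C5 radical and keeps oxygen on C6, a mode established for 2,3-epoxy alcohols leading to 1,3-diols, and hydrogen-atom transfer should come from the α face, opposite the C1 methyl and the two titanium-bound β oxygens, setting 5α-H.

Step 19
Reactants: 27 2β-acetoxy-10β-(triethylsilyloxy)-5αH-dauc-8-ene-4β,6β-diol
Product: 28 2β-acetoxy-4β-hydroxy-10β-(triethylsilyloxy)-5αH-dauc-8-en-6-one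
Conditions: Dess-Martin periodinane, pyridine, CH2Cl2, 0 °C
Reagents that add atoms: none
Why: Neutral Dess-Martin oxidation takes the secondary C6 alcohol only and is the standard way to reach a β,γ-unsaturated β'-hydroxy ketone without conjugation of C8=C9, C5 epimerisation or retro-aldol cleavage.

Step 20
Reactants: 28 2β-acetoxy-4β-hydroxy-10β-(triethylsilyloxy)-5αH-dauc-8-en-6-one
Product: 29 2β-acetoxy-10β-(triethylsilyloxy)-5αH-dauc-8-ene-4β,6α-diol
Conditions: Me4NBH(OAc)3, MeCN/AcOH, -30 °C
Reagents that add atoms: none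
Why: In this Evans-Saksena hydroxyl-directed reduction the borohydride exchanges onto 4β-OH and passes hydride intramolecularly to the β face of the C6 carbonyl, giving the anti-1,3-diol, that is 6α-OH.

Step 21
Reactants: 29 2β-acetoxy-10β-(triethylsilyloxy)-5αH-dauc-8-ene-4β,6α-diol
Product: 30 2β-acetoxy-8α,9α-epoxy-10β-(triethylsilyloxy)-5αH-daucane-4β,6α-diol
Conditions: VO(acac)2 (5 mol %), t-BuOOH (decane), CH2Cl2, 0 °C to rt
Reagents that add atoms: tert-butyl hydroperoxide CC(C)(C)OO
Why: Vanadium-catalysed epoxidation directed by the homoallylic 6α-OH delivers oxygen to the α face of C8=C9, and the 10β-silyloxy group blocks the opposite face, so both effects point the same way.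

Step 22
Reactants: 30 2β-acetoxy-8α,9α-epoxy-10β-(triethylsilyloxy)-5αH-daucane-4β,6α-diol; 31 4-methoxybenzoyl chloride
Product: 32 2β-acetoxy-8α,9α-epoxy-4β-hydroxy-10β-(triethylsilyloxy)-5αH-daucan-6α-yl 4-methoxybenzoate
Conditions: 31 (1.5 equiv), DMAP, Et3N, CH2Cl2, 0 °C to rt
Reagents that add atoms: none
Why: DMAP-catalysed acylation takes the only secondary free hydroxyl (C6), because the tertiary C4-OH of such 4,6-diols does not acylate under these conditions.

Step 23
Reactants: 32 2β-acetoxy-8α,9α-epoxy-4β-hydroxy-10β-(triethylsilyloxy)-5αH-daucan-6α-yl 4-methoxybenzoate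
Product: 33 target CNP0371526.1, 2β-acetoxy-8α,9α-epoxy-4β,10β-dihydroxy-5αH-daucan-6α-yl 4-methoxybenzoate
Conditions: HF·pyridine, excess pyridine, THF, 0 °C
Reagents that add atoms: none
Why: Buffered hydrogen fluoride removes the labile triethylsilyl ether under non-basic conditions, so neither O2/O10 acetyl migration nor Payne rearrangement of the epoxy alcohol is triggered, and the short cold exposure should spare the oxirane.

Compound list
1 | (R)-4-(tert-butyldimethylsilyloxy)cyclopent-2-en-1-one | O=C1C[C@@H](O[Si](C)(C)C(C)(C)C)C=C1 | starting material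
2 | (3R,4R)-4-(tert-butyldimethylsilyloxy)-3-methyl-1-(trimethylsilyloxy)cyclopent-1-ene | C[C@@H]1C=C(O[Si](C)(C)C)C[C@H]1O[Si](C)(C)C(C)(C)C | intermediate
3 | (R)-4-(tert-butyldimethylsilyloxy)-3-methylcyclopent-2-en-1-one | CC1=CC(=O)C[C@H]1O[Si](C)(C)C(C)(C)C | intermediate
4 | (R)-4-(tert-butyldimethylsilyloxy)-2-iodo-3-methylcyclopent-2-en-1-one | CC1=C(I)C(=O)C[C@H]1O[Si](C)(C)C(C)(C)C | intermediate
5 | propargyl alcohol | C#CCO | starting material
6 | bromomagnesium (Z)-3-(bromomagnesio)-2-methylprop-2-en-1-olate (not isolated) | C/C(CO[Mg]Br)=C/[Mg]Br | intermediate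
7 | (Z)-3-iodo-2-methylprop-2-en-1-ol | OC/C(C)=C\I | intermediate
8 | [(1R,2R)-2-iodo-1-methylcyclopropyl]methanol, I cis to CH2OH | OC[C@@]1(C)C[C@H]1I | intermediate
9 | lithium (cis-2-lithio-1-methylcyclopropyl)methanolate, configuration of 8 (not isolated) | [Li]OC[C@@]1(C)C[C@H]1[Li] | intermediate
10 | chlorozinc [cis-2-(chlorozincio)-1-methylcyclopropyl]methanolate, configuration of 8 (not isolated) | Cl[Zn]OC[C@@]1(C)C[C@H]1[Zn]Cl | intermediate
11 | (4R)-4-(tert-butyldimethylsilyloxy)-2-[(1R,2S)-2-(hydroxymethyl)-2-methylcyclopropyl]-3-methylcyclopent-2-en-1-one | CC1=C([C@@H]2C[C@]2(C)CO)C(=O)C[C@H]1O[Si](C)(C)C(C)(C)C | intermediate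
12 | (4R)-4-(tert-butyldimethylsilyloxy)-2-[(1R,2S)-2-formyl-2-methylcyclopropyl]-3-methylcyclopent-2-en-1-one | CC1=C([C@@H]2C[C@]2(C)C=O)C(=O)C[C@H]1O[Si](C)(C)C(C)(C)C | intermediate
13 | 2-(dichloromethyl)-4,4,5,5-tetramethyl-1,3,2-dioxaborolane | ClC(Cl)B1OC(C)(C)C(C)(C)O1 | starting material
14 | [bis(dichlorochromio)methyl]boronic acid pinacol ester (not isolated) | Cl[Cr](Cl)C([Cr](Cl)Cl)B1OC(C)(C)C(C)(C)O1 | intermediate
15 | cis-divinylcyclopropane: (4R)-4-(tert-butyldimethylsilyloxy)-3-methyl-2-{(1R,2R)-2-methyl-2-[(E)-2-(pinacolatoboryl)ethenyl]cyclopropyl}cyclopent-2-en-1-one | CC1=C([C@@H]2C[C@]2(C)/C=C/B3OC(C)(C)C(C)(C)O3)C(=O)C[C@H]1O[Si](C)(C)C(C)(C)C | intermediate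
16 | 2β-(tert-butyldimethylsilyloxy)-1β,8-dimethyl-10α-(pinacolatoboryl)bicyclo[5.3.0]deca-5,8-dien-4-one | C1=C2C(=O)C[C@@H](O[Si](C)(C)C(C)(C)C)[C@]2(C)[C@H](B3OC(C)(C)C(C)(C)O3)C=C(C)C1 | intermediate
17 | 2β-(tert-butyldimethylsilyloxy)-10α-hydroxy-1β,8-dimethylbicyclo[5.3.0]deca-5,8-dien-4-one | C1=C2C(=O)C[C@@H](O[Si](C)(C)C(C)(C)C)[C@]2(C)[C@H](O)C=C(C)C1 | intermediate
18 | isopropylmagnesium chloride | CC(C)[Mg]Cl | starting material
19 | isopropylcerium dichloride (not isolated) | CC(C)[Ce](Cl)Cl | intermediate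
20 | 2β-(tert-butyldimethylsilyloxy)dauca-5,8-diene-4β,10α-diol | C1=C2[C@](O)(C(C)C)C[C@@H](O[Si](C)(C)C(C)(C)C)[C@]2(C)[C@H](O)C=C(C)C1 | intermediate
21 | dauca-5,8-diene-2β,4β,10α-triol | C1=C2[C@](O)(C(C)C)C[C@@H](O)[C@]2(C)[C@H](O)C=C(C)C1 | intermediate
22 | 2β,4β-dihydroxydauca-5,8-dien-10-one | C1=C2[C@](O)(C(C)C)C[C@@H](O)[C@]2(C)C(=O)C=C(C)C1 | intermediate
23 | 2β-acetoxy-4β-hydroxydauca-5,8-dien-10-one | C1=C2[C@](O)(C(C)C)C[C@@H](OC(C)=O)[C@]2(C)C(=O)C=C(C)C1 | intermediate
24 | 2β-acetoxydauca-5,8-diene-4β,10β-diol | C1=C2[C@](O)(C(C)C)C[C@@H](OC(C)=O)[C@]2(C)[C@@H](O)C=C(C)C1 | intermediate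
25 | 2β-acetoxy-10β-(triethylsilyloxy)dauca-5,8-dien-4β-ol | C1=C2[C@](O)(C(C)C)C[C@@H](OC(C)=O)[C@]2(C)[C@@H](O[Si](CC)(CC)CC)C=C(C)C1 | intermediate
26 | 2β-acetoxy-5β,6β-epoxy-10β-(triethylsilyloxy)dauc-8-en-4β-ol | O1[C@@H]2CC(C)=C[C@H](O[Si](CC)(CC)CC)[C@]3(C)[C@]12[C@](O)(C(C)C)C[C@H]3OC(C)=O | intermediate
27 | 2β-acetoxy-10β-(triethylsilyloxy)-5αH-dauc-8-ene-4β,6β-diol | O[C@@H]1CC(C)=C[C@H](O[Si](CC)(CC)CC)[C@]2(C)[C@@H]1[C@](O)(C(C)C)C[C@H]2OC(C)=O | intermediate
28 | 2β-acetoxy-4β-hydroxy-10β-(triethylsilyloxy)-5αH-dauc-8-en-6-one | O=C1CC(C)=C[C@H](O[Si](CC)(CC)CC)[C@]2(C)[C@@H]1[C@](O)(C(C)C)C[C@H]2OC(C)=O | intermediate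
29 | 2β-acetoxy-10β-(triethylsilyloxy)-5αH-dauc-8-ene-4β,6α-diol | O[C@H]1CC(C)=C[C@H](O[Si](CC)(CC)CC)[C@]2(C)[C@@H]1[C@](O)(C(C)C)C[C@H]2OC(C)=O | intermediate
30 | 2β-acetoxy-8α,9α-epoxy-10β-(triethylsilyloxy)-5αH-daucane-4β,6α-diol | O[C@H]1C[C@@]2(C)O[C@H]2[C@H](O[Si](CC)(CC)CC)[C@]3(C)[C@@H]1[C@](O)(C(C)C)C[C@H]3OC(C)=O | intermediate
31 | 4-methoxybenzoyl chloride | COc1ccc(C(Cl)=O)cc1 | starting material
32 | 10-O-triethylsilyl ether of the target | COc1ccc(C(=O)O[C@H]2C[C@@]3(C)O[C@H]3[C@H](O[Si](CC)(CC)CC)[C@]3(C)[C@@H]2[C@](O)(C(C)C)C[C@H]3OC(C)=O)cc1 | intermediate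
33 | CNP0371526.1 | COc1ccc(C(=O)O[C@H]2C[C@@]3(C)O[C@H]3[C@H](O)[C@]3(C)[C@@H]2[C@](O)(C(C)C)C[C@H]3OC(C)=O)cc1 | target

Total steps: 23. Longest linear sequence: 21 (from 1: steps 1 to 3 and 6 to 23).

Steps most likely to fail

Step 9. The inward C1 methyl raises the boat barrier. Prolonged heating could then let loss or 1,3-migration of the allylic boron, or cis-trans isomerisation of the cyclopropane, overtake the [3,3] shift. The fallback replaces the boron terminus by a smaller, thermally inert oxygen terminus; it sets out from aldehyde 12 and returns at alcohol 17. Wittig olefination of 12 with (4-methoxybenzyloxymethyl)triphenylphosphonium chloride and NaHMDS at -78 °C, followed by separation of the E isomer, gives the (E)-2-(4-methoxybenzyloxy)ethenyl cyclopropane F1. Heating in toluene brings about the same ring expansion and gives the 10α-(4-methoxybenzyloxy) dienone F2. Buffered DDQ then frees the hydroxyl to give 17.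

Step 18. Hydrogen-atom transfer to the crowded C5 radical may show poor facial selectivity, or over-reduction may expel the neighbouring C4 oxygen and regenerate an alkene. The fallback reverses the order in which the two alkenes are addressed; it sets out from diol 24 and returns at target 33. Excess TESOTf with 2,6-lutidine gives the 4,10-bis(triethylsilyl) ether of the diene F3. One equivalent of buffered m-CPBA should attack the less hindered C8=C9 on its convex α face, anti to the 10β-silyloxy group, and give the 8α,9α-monoepoxide F4. With only C5=C6 left, BH3·THF followed by sodium perborate adds H and OH syn on the α face and gives the 5αH-6α-alcohol F5. Acylation with 31 and DMAP gives the bis(triethylsilyl) ether of the target F6, and buffered HF·pyridine gives 33.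

Step 6. Transmetalation and reductive elimination between a neopentyl-type cyclopropylzinc and a doubly flanked iodoenone may be slow. Protonation of the organozinc or base-induced loss of the silyloxy group could then compete. The fallback joins two sp2 carbons first and builds the cyclopropane afterwards; it sets out from 7 and 4 and returns at 11. Iodide 7 is converted with t-BuLi and then ZnCl2 into the (Z)-alkenylzinc alkoxide F7, and Negishi coupling with 4 gives the (Z)-hydroxy dienone F8. The same dioxaborolane-controlled Simmons-Smith reaction, directed by the allylic hydroxyl to the C6=C8 alkene, then gives 11.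

Further compounds
F1 | step 9 | (4R)-4-(tert-butyldimethylsilyloxy)-2-{cis-2-[(E)-2-(4-methoxybenzyloxy)ethenyl]-2-methylcyclopropyl}-3-methylcyclopent-2-en-1-one, cyclopropane configured as in 12 | CC1=C([C@@H]2C[C@]2(C)/C=C/OCc3ccc(OC)cc3)C(=O)C[C@H]1O[Si](C)(C)C(C)(C)C
F2 | step 9 | 2β-(tert-butyldimethylsilyloxy)-10α-(4-methoxybenzyloxy)-1β,8-dimethylbicyclo[5.3.0]deca-5,8-dien-4-one | C1=C2C(=O)C[C@@H](O[Si](C)(C)C(C)(C)C)[C@]2(C)[C@H](OCc3ccc(OC)cc3)C=C(C)C1
F3 | step 18 | 2β-acetoxy-4β,10β-bis(triethylsilyloxy)dauca-5,8-diene | C1=C2[C@](O[Si](CC)(CC)CC)(C(C)C)C[C@@H](OC(C)=O)[C@]2(C)[C@@H](O[Si](CC)(CC)CC)C=C(C)C1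
F4 | step 18 | 2β-acetoxy-8α,9α-epoxy-4β,10β-bis(triethylsilyloxy)dauc-5-ene | C1=C2[C@](O[Si](CC)(CC)CC)(C(C)C)C[C@@H](OC(C)=O)[C@]2(C)[C@@H](O[Si](CC)(CC)CC)[C@@H]3O[C@]3(C)C1
F5 | step 18 | 2β-acetoxy-8α,9α-epoxy-4β,10β-bis(triethylsilyloxy)-5αH-daucan-6α-ol | O[C@H]1C[C@@]2(C)O[C@H]2[C@H](O[Si](CC)(CC)CC)[C@]3(C)[C@@H]1[C@](O[Si](CC)(CC)CC)(C(C)C)C[C@H]3OC(C)=O
F6 | step 18 | 4,10-bis(triethylsilyl) ether of the target | COc1ccc(C(=O)O[C@H]2C[C@@]3(C)O[C@H]3[C@H](O[Si](CC)(CC)CC)[C@]3(C)[C@@H]2[C@](O[Si](CC)(CC)CC)(C(C)C)C[C@H]3OC(C)=O)cc1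
F7 | step 6 | chlorozinc (Z)-3-(chlorozincio)-2-methylprop-2-en-1-olate | Cl[Zn]OC/C(C)=C\[Zn]Cl
F8 | step 6 | (4R)-4-(tert-butyldimethylsilyloxy)-2-[(Z)-3-hydroxy-2-methylprop-1-enyl]-3-methylcyclopent-2-en-1-one | CC1=C(/C=C(/C)CO)C(=O)C[C@H]1O[Si](C)(C)C(C)(C)C
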